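Time was what mattered here: over 3.0 min first product rose and fell again, so I asked how much of it still stood at the end of each flask.

| flask | substrate | partner | remark | time |
|---|---|---|---|---|
| dawn | 0.10 M | 0.095 M | run made earlier |  |
| winter | 0.10 M | 0.064 M | run made earlier |  |
| noon | 0.10 M | 0.14 M | run made earlier |  |
| cedar | 0.10 M | 0.0950 M (in portions, 3, over 2.5 min) | first portion at the start, last at 2.5 min | 3.0 min |
| larch | 0.10 M | 0.0950 M (fed, over 2.5 min) | all else is in the flask from the start; the feed brings no volume worth counting | 3.0 min |
| maple | 0.10 M | 0.0950 M | everything together at the start | 3.0 min |
| oak | 0.10 M (fed, over 2.5 min) | 0.0950 M | all else is in the flask from the start; the feed brings no volume worth counting | 3.0 min |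

| run | time / min | first product / % | bis adduct / % |
|---|---|---|---|
| dawn | 0.250 | 14.7 | 7.2 |
| dawn | 0.417 | 15.6 | 11.2 |
| dawn | 0.833 | 12.9 | 18.7 |
| dawn | 1.50 | 6.4 | 22.4 |
| dawn | 3.00 | 1.2 | 23.8 |
| winter | 0.200 | 11.3 | 2.0 |
| winter | 0.667 | 11.0 | 8.0 |
| winter | 1.00 | 8.8 | 10.1 |
| winter | 1.50 | 5.1 | 11.7 |
| winter | 2.50 | 2.3 | 12.4 |
| noon | 0.200 | 18.6 | 10.3 |
| noon | 0.333 | 19.2 | 17.2 |
| noon | 0.667 | 14.2 | 29.6 |
| noon | 1.33 | 6.8 | 40.0 |
| noon | 2.50 | 2.9 | 44.6 |

(each reading ± 0.5 percentage points)

- the earlier runs were read with a standard deviation of 0.5 percentage points
- steps under discussion: substrate + partner -> first product; substrate + partner -> other mono adduct; first product -> over-reaction product; partner + first product -> bis adduct; partner + other mono adduct -> bis adduct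

- the flask with the highest share of first product in first product plus bis adduct ("all alike" if they lie within 1.5 percentage points) (cedar / larch / maple / oak / all alike)
- share of first product in first product plus bis adduct at the end, cedar
- share of first product in first product plus bis adduct at the end, larch
- share of first product in first product plus bis adduct at the end, maple
- share of first product in first product plus bis adduct at the end, oak

I followed the dawn run in slow motion, with amounts in percent of the substrate charged. In the first instants both products grew together, for at 0.250 min first product read 14.7% and bis adduct 7.2%. In the middle, first product had passed its highest reading, 15.6% at 0.417 min, and stood at 12.9% at 0.833 min, while bis adduct climbed to 18.7%. [partner] had started at 0.095 M, below the 0.10 M of substrate, which made partner the limiting reagent. Towards the end, between 1.50 min and 3.00 min, first product lost 5.2 percentage points while bis adduct gained 1.4 points, so I took most of that loss to be the step to over-reaction product.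

So I reckoned with the fraction left and not the fraction made. The stretch read a net fade of 1.12 /min, net of whatever first product was still forming, so I held it as a floor for the loss. First product standing at the start would then keep at most 3.52% by 3.0 min, but first product standing 0.500 min before the end keeps at most 57.2%, the last-stretch survival. Maple has the dawn charge, whose last reading gives a share of 4.80%. I therefore ranked cedar first, with a whole portion of partner arriving at 2.5 min, then larch, and maple below both.

The forecast named cedar, with 22% for cedar, 21% for larch, 5% for maple and 14.5% for oak, holding that “late partner helps by making fresh first product just before the end”.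

The flasks gave 28.5% for cedar, 24.3% for larch, 5.06% for maple and 15.4% for oak, so cedar led.

    substrate + partner → first product (k = 0.260 /M/s)
    substrate + partner → other mono adduct (k = 0.190 /M/s)
    first product → over-reaction product (k = 0.0230 /s)
    partner + first product → bis adduct (k = 0.280 /M/s)
    partner + other mono adduct → bis adduct (k = 0.520 /M/s)

Cedar ended with bis adduct at 16.5% against 19.1% in larch. Reckoned with the constant of the step to over-reaction product, the last-stretch survival comes to at most 50.2%, below the 57.2% read from the dawn run. Just before its last addition cedar held 4.53% of first product, of which at most 2.27% stood at the end, so at least 4.3 points of its final 6.58% was newer. Larch held 8.10% at the end of its feed, of which at most 4.06% stood at the end, so at least 2.1 points of its final 6.13% was newer.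

The runs come from a simulation for substances that don't exist; noise was put on by code.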